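The cyclohexane ring is disconnected at C1–C14 and C12–C13. This exposes an oxonane-bridged 2,5-dihydrofuran whose C1=C10 double bond, extended by a 1-ethoxyvinyl group (C11, C12), is a 2-ethoxy-1,3-diene. A Diels–Alder reaction with methyl vinyl ketone closes the six-membered ring, forms both bonds and fixes C1 and, after equilibration, C14. It exploits the fusion of the cyclohexane to the tetrahydrofuran along C1–C10 and the C3–C8 bridge of the oxonane, which shields one diene face. The precursor is the bicyclic dienyl ether with a C3 triethylsilyl ether; its C7 methylene is kept latent as the C6=C7 allylsilane, so that later hydroboration touches only the isopropenyl group.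

Key step: step 15

Remarks on the chemistry
- Locants: C1 and C10 are the carbons shared by the cyclohexane (C1, C10, C11, C12, C13, C14) and the tetrahydrofuran (C1, C2, O, C9, C10). The oxonane runs from C2 through C3–C8 to C9. The oxepane is closed by C3–O–C16, with C15 between C16 and C14.
- The C7 methylene is carried from step 12 to step 19 as the C6=C7 allylsilane (CH2SiMe3 on C7) and released in step 20. An exposed 1,1-disubstituted C7 alkene would compete with the isopropenyl group in step 17. The diene unit, the bonds made and the ring closed in step 15 are unchanged.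
- Assumption: the [2,3] shift of step 12 may give both geometries of the C6=C7 bond. The ring-cis isomer is drawn; both converge in step 20.
- The C3 carbinol is made by methyl addition to an oxan-3-one (steps 7 and 8). A ketyl cyclisation of the corresponding methyl ketone would be expected to place the C3 oxygen trans to the C2 side chain, which is the wrong C3 epimer.

Step 1
Reactants: 1 methyl 4,4-dimethoxybutanoate
Product: 2 N-methoxy-N-methyl-4,4-dimethoxybutanamide
Conditions: MeNH(OMe)·HCl, i-PrMgCl, THF, −20 to 0 °C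
Reagents that add atoms: N,O-dimethylhydroxylamine hydrochloride CNOC.Cl
Why: Aminolysis of a methyl ester by the chloromagnesium amide of N,O-dimethylhydroxylamine (Weinreb amide formation) is general and leaves the dimethyl acetal untouched.

Step 2
Reactants: 2 N-methoxy-N-methyl-4,4-dimethoxybutanamide; 3 (2-bromoallyl)trimethylsilane
Product: 6 6,6-dimethoxy-2-[(trimethylsilyl)methyl]hex-1-en-3-one, via vinyllithium 4 (not isolated), via lithium hemiaminal 5 (not isolated)
Conditions: 3, t-BuLi (2 equiv), Et2O, −78 °C; then 2, −78 to 0 °C; aq NH4Cl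
Reagents that add atoms: none
Why: Bromine–lithium exchange gives the 2-lithioallylsilane, and its addition to the amide stops at the chelated tetrahedral adduct, which releases the enone only on work-up (Weinreb ketone synthesis).

Step 3
Reactants: 6 6,6-dimethoxy-2-[(trimethylsilyl)methyl]hex-1-en-3-one
Product: 7 (3S)-6,6-dimethoxy-2-[(trimethylsilyl)methyl]hex-1-en-3-ol
Conditions: (R)-2-methyl-CBS-oxazaborolidine (0.2 equiv), catecholborane, toluene, −78 °C; aq NaOH work-up
Reagents that add atoms: none
Why: In this Corey–Bakshi–Shibata reduction the 2-substituted vinyl group acts as the large and the primary alkyl chain as the small ketone substituent, so the (R)-catalyst should give the (S)-carbinol, and catecholborane at −78 °C does not hydroborate the alkene.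

Step 4
Reactants: 7 (3S)-6,6-dimethoxy-2-[(trimethylsilyl)methyl]hex-1-en-3-ol; 8 ethyl propiolate
Product: 9 ethyl (2E)-3-{[(3S)-6,6-dimethoxy-2-[(trimethylsilyl)methyl]hex-1-en-3-yl]oxy}prop-2-enoate
Conditions: N-methylmorpholine, CH2Cl2, rt
Reagents that add atoms: none
Why: Amine-catalysed oxa-Michael addition of a secondary alcohol to an ynoate gives the (E)-β-alkoxyacrylate without touching the carbinol stereocentre.

Step 5
Reactants: 9 ethyl (2E)-3-{[(3S)-6,6-dimethoxy-2-[(trimethylsilyl)methyl]hex-1-en-3-yl]oxy}prop-2-enoate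
Product: 10 ethyl (2E)-3-{[(3S)-6-oxo-2-[(trimethylsilyl)methyl]hex-1-en-3-yl]oxy}prop-2-enoate
Conditions: Amberlyst-15, THF/H2O (10:1), rt
Reagents that add atoms: water O
Why: Acid-catalysed hydrolysis of an unhindered dimethyl acetal is fast under conditions that neither cleave the vinylogous carbonate nor protodesilylate the allylsilane.

Step 6
Reactants: 10 ethyl (2E)-3-{[(3S)-6-oxo-2-[(trimethylsilyl)methyl]hex-1-en-3-yl]oxy}prop-2-enoate
Product: 11 ethyl 2-{(2S,3R,6S)-3-hydroxy-6-[3-(trimethylsilyl)prop-1-en-2-yl]oxan-2-yl}acetate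
Conditions: SmI2 (2.5 equiv), MeOH (3 equiv), THF, 0 °C
Reagents that add atoms: none
Why: Ketyl–olefin reductive cyclisation (6-exo addition of the ketyl to the β-alkoxyacrylate) through a chair with the C6 substituent and the acrylate equatorial is known to give 2,6-cis-2,3-trans oxan-3-ols, which sets C2 from C6, while the C3 carbinol is oxidised in the next step.

Step 7
Reactants: 11 ethyl 2-{(2S,3R,6S)-3-hydroxy-6-[3-(trimethylsilyl)prop-1-en-2-yl]oxan-2-yl}acetate
Product: 12 ethyl 2-{(2S,6S)-3-oxo-6-[3-(trimethylsilyl)prop-1-en-2-yl]oxan-2-yl}acetate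
Conditions: Dess–Martin periodinane, CH2Cl2, rt
Reagents that add atoms: none
Why: Dess–Martin oxidation of a secondary alcohol is non-basic, so C2 is not epimerised, the β-alkoxy ester is not opened and the allylsilane is untouched.

Step 8
Reactants: 12 ethyl 2-{(2S,6S)-3-oxo-6-[3-(trimethylsilyl)prop-1-en-2-yl]oxan-2-yl}acetate
Product: 13 ethyl 2-{(2S,3S,6S)-3-hydroxy-3-methyl-6-[3-(trimethylsilyl)prop-1-en-2-yl]oxan-2-yl}acetate
Conditions: MeMgCl, THF, −78 °C; aq NH4Cl at −78 °C
Reagents that add atoms: methylmagnesium chloride C[Mg]Cl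
Why: Grignard addition to the ketone outpaces attack on the ester at −78 °C, and equatorial attack anti to the ring C2–O bond (Felkin–Anh polar model) should place the methyl trans and the hydroxyl cis to the C2 acetate arm, the cold quench keeping the cis hydroxy ester from lactonising.

Step 9
Reactants: 13 ethyl 2-{(2S,3S,6S)-3-hydroxy-3-methyl-6-[3-(trimethylsilyl)prop-1-en-2-yl]oxan-2-yl}acetate
Product: 14 ethyl 2-{(2S,3S,6S)-3-methyl-3-[(triethylsilyl)oxy]-6-[3-(trimethylsilyl)prop-1-en-2-yl]oxan-2-yl}acetate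
Conditions: TESOTf, 2,6-lutidine, CH2Cl2, −78 to 0 °C
Reagents that add atoms: triethylsilyl trifluoromethanesulfonate CC[Si](CC)(CC)OS(=O)(=O)C(F)(F)F
Why: Silyl triflate with a hindered base is the standard silylation of a tertiary alcohol, which must be masked against O–H insertion and lactonisation in the carbenoid step.

Step 10
Reactants: 14 ethyl 2-{(2S,3S,6S)-3-methyl-3-[(triethylsilyl)oxy]-6-[3-(trimethylsilyl)prop-1-en-2-yl]oxan-2-yl}acetate
Product: 15 2-{(2S,3S,6S)-3-methyl-3-[(triethylsilyl)oxy]-6-[3-(trimethylsilyl)prop-1-en-2-yl]oxan-2-yl}acetic acid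
Conditions: LiOH, THF/MeOH/H2O, rt; 1 M HCl to pH 4 at 0 °C
Reagents that add atoms: lithium hydroxide [Li+].[OH-]
Why: Saponification of an unhindered ethyl ester proceeds without retro-oxa-Michael opening of the carboxylate, and the tertiary silyl ether survives aqueous base.

Step 11
Reactants: 15 2-{(2S,3S,6S)-3-methyl-3-[(triethylsilyl)oxy]-6-[3-(trimethylsilyl)prop-1-en-2-yl]oxan-2-yl}acetic acid
Product: 17 1-diazo-3-{(2S,3S,6S)-3-methyl-3-[(triethylsilyl)oxy]-6-[3-(trimethylsilyl)prop-1-en-2-yl]oxan-2-yl}propan-2-one, via mixed anhydride 16 (not isolated)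
Conditions: i-BuOCOCl, Et3N, Et2O, 0 °C; then CH2N2 (Et2O), 0 °C to rt
Reagents that add atoms: diazomethane C=[N+]=[N-]
Why: Acylation of diazomethane by a mixed carbonic anhydride (first stage of the Arndt–Eistert sequence) gives the α-diazoketone without acid that would endanger the silyl ether or the allylsilane.

Step 12
Reactants: 17 1-diazo-3-{(2S,3S,6S)-3-methyl-3-[(triethylsilyl)oxy]-6-[3-(trimethylsilyl)prop-1-en-2-yl]oxan-2-yl}propan-2-one
Product: 19 (1S,2S,5E,8S)-2-methyl-2-[(triethylsilyl)oxy]-6-[(trimethylsilyl)methyl]-11-oxabicyclo[6.2.1]undec-5-en-9-one, via oxonium ylide 18 (not isolated)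
Conditions: Cu(hfacac)2 (5 mol %), CH2Cl2, reflux
Reagents that add atoms: none
Why: The copper carbenoid is trapped by the ring oxygen as a five-membered oxonium ylide, whose [2,3]-sigmatropic shift of the C6 allyl unit expands the oxane by three atoms to the oxonane-bridged furanone (established for 6-vinyl-oxan-2-yl diazoketones), with C9 forced cis to C2 by the bridge and C6 becoming an alkene carbon.

Step 13
Reactants: 19 (1S,2S,5E,8S)-2-methyl-2-[(triethylsilyl)oxy]-6-[(trimethylsilyl)methyl]-11-oxabicyclo[6.2.1]undec-5-en-9-one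
Product: 21 (1S,2S,5E,8S)-2-methyl-2-[(triethylsilyl)oxy]-6-[(trimethylsilyl)methyl]-11-oxabicyclo[6.2.1]undeca-5,9-dien-9-yl trifluoromethanesulfonate, via sodium enolate 20 (not isolated)
Conditions: NaHMDS, THF, −78 °C; then PhNTf2, −78 to 0 °C; aq NH4Cl
Reagents that add atoms: N-phenylbis(trifluoromethanesulfonimide) O=S(=O)(N(c1ccccc1)S(=O)(=O)C(F)(F)F)C(F)(F)F
Why: Kinetic deprotonation occurs at the C1 methylene and not at the oxygenated C9 methine, and O-sulfonylation of the enolate gives the C1=C10 enol triflate (standard enol triflate formation).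

Step 14
Reactants: 21 (1S,2S,5E,8S)-2-methyl-2-[(triethylsilyl)oxy]-6-[(trimethylsilyl)methyl]-11-oxabicyclo[6.2.1]undeca-5,9-dien-9-yl trifluoromethanesulfonate; 22 tributyl(1-ethoxyvinyl)stannane
Product: 23 (1S,2S,5E,8S)-9-(1-ethoxyvinyl)-2-methyl-2-[(triethylsilyl)oxy]-6-[(trimethylsilyl)methyl]-11-oxabicyclo[6.2.1]undeca-5,9-diene
Conditions: Pd(PPh3)4 (5 mol %), LiCl, THF, reflux
Reagents that add atoms: none
Why: Chloride-assisted Stille coupling of an enol triflate with a 1-alkoxyvinylstannane is a standard route to 2-alkoxy-1,3-dienes and tolerates the silyl ether and the allylsilane.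

Step 15
Reactants: 23 (1S,2S,5E,8S)-9-(1-ethoxyvinyl)-2-methyl-2-[(triethylsilyl)oxy]-6-[(trimethylsilyl)methyl]-11-oxabicyclo[6.2.1]undeca-5,9-diene; 24 methyl vinyl ketone
Product: 26 tricyclic C10=C11 ethyl enol ether with 14R acetyl group (1S,2S,3S,9S; C3 triethylsilyl ether; C6=C7 allylsilane), via endo adduct 25 (not isolated)
Conditions: methyl vinyl ketone (freshly distilled from K2CO3, 5 equiv), BHT (cat.), toluene, base-washed glassware, 70 °C; evaporate; K2CO3, MeOH, rt
Reagents that add atoms: none
Why: The electron-rich diene C12=C11–C10=C1, which can adopt the s-cis conformation, and the electron-poor enone combine in a single-step [4+2] cycloaddition with unequal bond formation, the well-known Diels–Alder reaction of 2-alkoxy-1,3-dienes with vinyl ketones. The cyclohexene ring is closed by suprafacial addition of the dienophile across the diene termini C1 and C12 in an intermolecular cycloaddition, which leaves the C10=C11 enol ether as a masked C11 ketone. C1 is controlled by the C3–C8 chain, since the dienophile can reach C1 only from the dihydrofuran face that this chain does not cover, so that H1 ends syn to the bridge. C14 is set thermodynamically: the endo transition state gives the epimer with acetyl cis to C2, and K2CO3 in methanol equilibrates it through the ketone enolate to the trans, equatorial 14R isomer. Regiochemistry follows from the donor on C11, which puts the largest HOMO coefficient on C12, so that C12 pairs with the electrophilic β-carbon of the enone and the acetyl group ends on C14. Heating without Lewis acid keeps the allylsilane, the silyl ether and the acid-labile enol ether intact.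

Step 16
Reactants: 26 tricyclic enol ether with 14R acetyl group
Product: 27 tricyclic enol ether with C14 isopropenyl group (1S,2S,3S,9S,14R)
Conditions: Ph3PCH3Br, KOt-Bu, THF, 0 °C to rt
Reagents that add atoms: methyltriphenylphosphonium bromide C[P+](c1ccccc1)(c1ccccc1)c1ccccc1.[Br-]
Why: Wittig methylenation of the methyl ketone is safe because C14 is already the thermodynamic epimer and C11 is masked as the non-electrophilic enol ether.

Step 17
Reactants: 27 tricyclic enol ether with C14 isopropenyl group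
Product: 29 tricyclic enol ether with (15R)-C16 primary alcohol (1S,2S,3S,9S,14S,15R), via trialkylborane 28 (not isolated)
Conditions: (−)-Ipc2BH, THF, −25 to 0 °C; then NaOH, H2O2, 0 °C to rt
Reagents that add atoms: hydrogen peroxide OO
Why: Hydroboration–oxidation with this bulky dialkylborane (Brown hydroboration) adds boron only to the terminal carbon of the isopropenyl group, the trisubstituted allylsilane and the tetrasubstituted enol ether being far less reactive, and the reagent from (+)-α-pinene is chosen because its reported preference with 2-methyl-1-alkenes is for the (R)-2-methylalkan-1-ol, here 15R, the oxidation proceeding with retention.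

Step 18
Reactants: 29 tricyclic enol ether with (15R)-C16 primary alcohol
Product: 30 cis-fused C11 ketone with free C3 and C16 hydroxyls (1S,2S,3S,9S,10R,14S,15R; allylsilane retained)
Conditions: 1 M HCl, THF, 0 °C to rt
Reagents that add atoms: water O
Why: Acid hydrolysis of the enol ether gives the C11 ketone with C10 equilibrated through the enol to the strongly favoured cis ring fusion, and the same medium cleaves the triethylsilyl ether, any early loss of the allylic silicon being harmless because both forms converge in step 20.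

Step 19
Reactants: 30 cis-fused C11 ketone with free C3 and C16 hydroxyls
Product: 32 tetracyclic oxepane C11 ketone with C6=C7 allylsilane, via C16 triflate 31 (not isolated)
Conditions: Tf2O (1.1 equiv), 2,6-lutidine, CH2Cl2, −78 to 0 °C
Reagents that add atoms: none
Why: Selective triflation of the primary alcohol is followed by intramolecular Williamson-type SN2 displacement by the C3 tertiary hydroxyl (7-exo-tet), a closure known for this oxepane in related diterpenoids, with C15 untouched.

Step 20
Reactants: 32 tetracyclic oxepane C11 ketone with C6=C7 allylsilane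
Product: 33 tetracyclic oxepane C11 ketone with C7 exocyclic methylene (1S,2S,3S,9S,10R,14S,15R)
Conditions: TsOH·H2O, CH2Cl2, 0 °C to rt
Reagents that add atoms: none
Why: Protodesilylation of the allylsilane (SE2′) puts the proton on C6 and moves the double bond to the exocyclic C7 position for either C6=C7 geometry, and with the C3 oxygen already tied into the oxepane no hydroxyl can add across the ring to the C7 cation.

Step 21
Reactants: 33 tetracyclic oxepane C11 ketone with C7 exocyclic methylene
Product: 35 (12S)-12-hydroxy C11 ketone, via potassium enolate 34 (not isolated)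
Conditions: KHMDS, THF, −78 °C; then 2-(phenylsulfonyl)-3-phenyloxaziridine, −78 °C; aq NH4Cl
Reagents that add atoms: 2-(phenylsulfonyl)-3-phenyloxaziridine O=S(=O)(N1OC1c1ccccc1)c1ccccc1
Why: Kinetic enolisation towards the C12 methylene and enolate hydroxylation with a Davis oxaziridine, which ignores the isolated C7 alkene, should deliver oxygen on the convex face away from the axial C10–C9 bond, which is also the equatorial and thermodynamically preferred 12S position.

Step 22
Reactants: 35 (12S)-12-hydroxy C11 ketone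
Product: 36 (12S)-12-hydroxy-11-methylene compound
Conditions: Zn, CH2Br2, TiCl4, THF/CH2Cl2, 0 °C to rt
Reagents that add atoms: dibromomethane BrCBr
Why: Takai–Lombardo methylenation uses a non-basic zinc/titanium methylene reagent that olefinates hindered, enolisable and hydroxylated ketones without epimerisation, ketol shift or β-elimination of the C9 oxygen.

Step 23
Reactants: 36 (12S)-12-hydroxy-11-methylene compound
Product: 37 (11S,12S)-spiro-epoxy alcohol (epoxide oxygen on C11 cis to the C12 hydroxyl)
Conditions: VO(acac)2 (5 mol %), t-BuOOH, CH2Cl2, 0 °C to rt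
Reagents that add atoms: tert-butyl hydroperoxide CC(C)(C)OO
Why: Hydroxyl-directed vanadium-catalysed epoxidation oxidises only the allylic-alcohol alkene, not the isolated C7 methylene, and delivers oxygen to the face of the C12 hydroxyl, which is also the convex face of the cis-fused bicycle.

Step 24
Reactants: 37 (11S,12S)-spiro-epoxy alcohol
Product: 38 (11R,12S)-11,12-diol (cis; C11 methyl)
Conditions: LiEt3BH, THF, 0 °C to rt; H2O
Reagents that add atoms: none
Why: Hydride opening of the 2,2-disubstituted epoxide at its unhindered methylene carbon (SN2) converts that carbon into the C11 methyl group and leaves the C11–O bond, hence the 11R carbinol, unchanged.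

Step 25
Reactants: 38 (11R,12S)-11,12-diol; 39 octanoyl chloride
Product: 40 CNP0286133.1, the (1S,2S,3S,9S,10R,11R,12S,14S,15R) C12 octanoate
Conditions: pyridine, DMAP (cat.), CH2Cl2, 0 °C to rt
Reagents that add atoms: none
Why: DMAP-catalysed acylation discriminates between the secondary C12 hydroxyl and the hindered tertiary C11 hydroxyl, so the monoester should form without protection.

Compound list
1 | methyl 4,4-dimethoxybutanoate | COC(=O)CCC(OC)OC | starting material
2 | N-methoxy-N-methyl-4,4-dimethoxybutanamide | CON(C)C(=O)CCC(OC)OC | intermediate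
3 | (2-bromoallyl)trimethylsilane | C=C(Br)C[Si](C)(C)C | starting material
4 | [3-(trimethylsilyl)prop-1-en-2-yl]lithium | [Li]C(=C)C[Si](C)(C)C | intermediate
5 | lithium hemiaminal (tetrahedral adduct of 4 and 2) | CON(C)C([O-])(CCC(OC)OC)C(=C)C[Si](C)(C)C.[Li+] | intermediate
6 | 6,6-dimethoxy-2-[(trimethylsilyl)methyl]hex-1-en-3-one | C=C(C[Si](C)(C)C)C(=O)CCC(OC)OC | intermediate
7 | (3S)-6,6-dimethoxy-2-[(trimethylsilyl)methyl]hex-1-en-3-ol | C=C(C[Si](C)(C)C)[C@@H](O)CCC(OC)OC | intermediate
8 | ethyl propiolate | CCOC(=O)C#C | starting material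
9 | ethyl (2E)-3-{[(3S)-6,6-dimethoxy-2-[(trimethylsilyl)methyl]hex-1-en-3-yl]oxy}prop-2-enoate | CCOC(=O)/C=C/O[C@H](C(=C)C[Si](C)(C)C)CCC(OC)OC | intermediate
10 | ethyl (2E)-3-{[(3S)-6-oxo-2-[(trimethylsilyl)methyl]hex-1-en-3-yl]oxy}prop-2-enoate | CCOC(=O)/C=C/O[C@H](C(=C)C[Si](C)(C)C)CCC=O | intermediate
11 | ethyl 2-{(2S,3R,6S)-3-hydroxy-6-[3-(trimethylsilyl)prop-1-en-2-yl]oxan-2-yl}acetate (2,6-cis, 2,3-trans) | CCOC(=O)C[C@@H]1O[C@H](C(=C)C[Si](C)(C)C)CC[C@H]1O | intermediate
12 | ethyl 2-{(2S,6S)-3-oxo-6-[3-(trimethylsilyl)prop-1-en-2-yl]oxan-2-yl}acetate | CCOC(=O)C[C@@H]1O[C@H](C(=C)C[Si](C)(C)C)CCC1=O | intermediate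
13 | ethyl 2-{(2S,3S,6S)-3-hydroxy-3-methyl-6-[3-(trimethylsilyl)prop-1-en-2-yl]oxan-2-yl}acetate (hydroxyl cis to the C2 arm) | CCOC(=O)C[C@@H]1O[C@H](C(=C)C[Si](C)(C)C)CC[C@]1(C)O | intermediate
14 | ethyl 2-{(2S,3S,6S)-3-methyl-3-[(triethylsilyl)oxy]-6-[3-(trimethylsilyl)prop-1-en-2-yl]oxan-2-yl}acetate | CCOC(=O)C[C@@H]1O[C@H](C(=C)C[Si](C)(C)C)CC[C@]1(C)O[Si](CC)(CC)CC | intermediate
15 | 2-{(2S,3S,6S)-3-methyl-3-[(triethylsilyl)oxy]-6-[3-(trimethylsilyl)prop-1-en-2-yl]oxan-2-yl}acetic acid | OC(=O)C[C@@H]1O[C@H](C(=C)C[Si](C)(C)C)CC[C@]1(C)O[Si](CC)(CC)CC | intermediate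
16 | isobutyl carbonic mixed anhydride of 15 | CC(C)COC(=O)OC(=O)C[C@@H]1O[C@H](C(=C)C[Si](C)(C)C)CC[C@]1(C)O[Si](CC)(CC)CC | intermediate
17 | 1-diazo-3-{(2S,3S,6S)-3-methyl-3-[(triethylsilyl)oxy]-6-[3-(trimethylsilyl)prop-1-en-2-yl]oxan-2-yl}propan-2-one | [N-]=[N+]=CC(=O)C[C@@H]1O[C@H](C(=C)C[Si](C)(C)C)CC[C@]1(C)O[Si](CC)(CC)CC | intermediate
18 | bicyclic oxonium ylide (oxane oxygen bonded to the former diazo carbon) | O=C1C[C@@H]2[O+]([CH-]1)[C@H](C(=C)C[Si](C)(C)C)CC[C@]2(C)O[Si](CC)(CC)CC | intermediate
19 | (1S,2S,5E,8S)-2-methyl-2-[(triethylsilyl)oxy]-6-[(trimethylsilyl)methyl]-11-oxabicyclo[6.2.1]undec-5-en-9-one (oxa-bridged C10 ketone; 2S,3S,9S in skeleton locants; ring-cis C6=C7) | O=C1C[C@@H]2O[C@H]1C/C(C[Si](C)(C)C)=C\CC[C@]2(C)O[Si](CC)(CC)CC | intermediate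
20 | sodium C1=C10 enolate of 19 | [Na+].[O-]C1=C[C@@H]2O[C@H]1C/C(C[Si](C)(C)C)=C\CC[C@]2(C)O[Si](CC)(CC)CC | intermediate
21 | (1S,2S,5E,8S)-2-methyl-2-[(triethylsilyl)oxy]-6-[(trimethylsilyl)methyl]-11-oxabicyclo[6.2.1]undeca-5,9-dien-9-yl trifluoromethanesulfonate | O=S(=O)(OC1=C[C@@H]2O[C@H]1C/C(C[Si](C)(C)C)=C\CC[C@]2(C)O[Si](CC)(CC)CC)C(F)(F)F | intermediate
22 | tributyl(1-ethoxyvinyl)stannane | CCCC[Sn](CCCC)(CCCC)C(=C)OCC | starting material
23 | (1S,2S,5E,8S)-9-(1-ethoxyvinyl)-2-methyl-2-[(triethylsilyl)oxy]-6-[(trimethylsilyl)methyl]-11-oxabicyclo[6.2.1]undeca-5,9-diene (oxa-bridged 2-ethoxy-1,3-diene) | C=C(OCC)C1=C[C@@H]2O[C@H]1C/C(C[Si](C)(C)C)=C\CC[C@]2(C)O[Si](CC)(CC)CC | intermediate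
24 | methyl vinyl ketone | C=CC(C)=O | starting material
25 | endo cycloadduct, the 14S epimer of 26 (acetyl cis to C2) | CC(=O)[C@H]1CCC(OCC)=C2[C@H]1[C@@H]3O[C@H]2C/C(C[Si](C)(C)C)=C\CC[C@]3(C)O[Si](CC)(CC)CC | intermediate
26 | tricyclic C10=C11 ethyl enol ether with 14R acetyl group trans to C2 (1S,2S,3S,9S; C3 triethylsilyl ether; C6=C7 allylsilane) | CC(=O)[C@@H]1CCC(OCC)=C2[C@H]1[C@@H]3O[C@H]2C/C(C[Si](C)(C)C)=C\CC[C@]3(C)O[Si](CC)(CC)CC | intermediate
27 | tricyclic enol ether with C14 isopropenyl group (1S,2S,3S,9S,14R) | C=C(C)[C@@H]1CCC(OCC)=C2[C@H]1[C@@H]3O[C@H]2C/C(C[Si](C)(C)C)=C\CC[C@]3(C)O[Si](CC)(CC)CC | intermediate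
28 | C16 bis(isopinocampheyl)borane adduct of 27 | C[C@H]5[C@H](B(C[C@H](C)[C@@H]1CCC(OCC)=C2[C@H]1[C@@H]3O[C@H]2C/C(C[Si](C)(C)C)=C\CC[C@]3(C)O[Si](CC)(CC)CC)[C@@H]7C[C@@H]8C[C@H]([C@H]7C)C8(C)C)C[C@@H]6C[C@H]5C6(C)C | intermediate
29 | tricyclic enol ether with (15R)-C16 primary alcohol (1S,2S,3S,9S,14S,15R) | OC[C@H](C)[C@@H]1CCC(OCC)=C2[C@H]1[C@@H]3O[C@H]2C/C(C[Si](C)(C)C)=C\CC[C@]3(C)O[Si](CC)(CC)CC | intermediate
30 | cis-fused C11 ketone with free C3 and C16 hydroxyls (1S,2S,3S,9S,10R,14S,15R; C6=C7 allylsilane) | OC[C@H](C)[C@@H]1CCC(=O)[C@@H]2[C@H]1[C@@H]3O[C@H]2C/C(C[Si](C)(C)C)=C\CC[C@]3(C)O | intermediate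
31 | C16 trifluoromethanesulfonate of 30 | O=S(=O)(OC[C@H](C)[C@@H]1CCC(=O)[C@@H]2[C@H]1[C@@H]3O[C@H]2C/C(C[Si](C)(C)C)=C\CC[C@]3(C)O)C(F)(F)F | intermediate
32 | tetracyclic oxepane C11 ketone with C6=C7 allylsilane (1S,2S,3S,9S,10R,14S,15R) | C[Si](C)(C)C/C1=C/CC[C@]2(C)OC[C@H](C)[C@@H]3CCC(=O)[C@@H]4[C@H]3[C@@H]2O[C@H]4C1 | intermediate
33 | tetracyclic oxepane C11 ketone with C7 exocyclic methylene (1S,2S,3S,9S,10R,14S,15R) | C=C1CCC[C@]2(C)OC[C@H](C)[C@@H]3CCC(=O)[C@@H]4[C@H]3[C@@H]2O[C@H]4C1 | intermediate
34 | potassium C11=C12 enolate of 33 | C=C1CCC[C@]2(C)OC[C@H](C)[C@@H]3CC=C([O-])[C@@H]4[C@H]3[C@@H]2O[C@H]4C1.[K+] | intermediate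
35 | (12S)-12-hydroxy C11 ketone (hydroxyl on the face of H1 and H10) | C=C1CCC[C@]2(C)OC[C@H](C)[C@@H]3C[C@H](O)C(=O)[C@@H]4[C@H]3[C@@H]2O[C@H]4C1 | intermediate
36 | (12S)-12-hydroxy-11-methylene compound (10S by priority change, same geometry) | C=C1CCC[C@]2(C)OC[C@H](C)[C@@H]3C[C@H](O)C(=C)[C@@H]4[C@H]3[C@@H]2O[C@H]4C1 | intermediate
37 | (11S,12S)-spiro-epoxy alcohol (epoxide oxygen on C11 cis to the C12 hydroxyl) | C=C1CCC[C@]2(C)OC[C@H](C)[C@@H]3C[C@H](O)[C@]5(OC5)[C@@H]4[C@H]3[C@@H]2O[C@H]4C1 | intermediate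
38 | (11R,12S)-11,12-diol with C11 methyl (cis-diol) | C=C1CCC[C@]2(C)OC[C@H](C)[C@@H]3C[C@H](O)[C@](C)(O)[C@@H]4[C@H]3[C@@H]2O[C@H]4C1 | intermediate
39 | octanoyl chloride | CCCCCCCC(Cl)=O | starting material
40 | CNP0286133.1, (1S,2S,3S,9S,10R,11R,12S,14S,15R) C12 octanoate | C=C1CCC[C@]2(C)OC[C@H](C)[C@@H]3C[C@H](OC(=O)CCCCCCC)[C@](C)(O)[C@@H]4[C@H]3[C@@H]2O[C@H]4C1 | target

Total step count: 25. Longest linear sequence: 25 steps (1 to 40). Compounds 3, 8, 22, 24 and 39 are commercial and enter directly.

Steps most likely to fail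

Step 15 (key step). The cycloaddition may be too slow at a temperature the acid- and heat-sensitive dienyl ether tolerates, so that hydrolysis of the diene or polymerisation of the enone takes over. The fallback makes the same two bonds with a more reactive dienophile and completes the methyl ketone afterwards. It sets out from diene 23: cycloaddition with acrolein at or below room temperature, followed by the same K2CO3/MeOH equilibration, should give the C14 aldehyde adduct F1. MeMgBr in THF at −78 °C should then give the C15 carbinol F2 (both carbinol epimers), and Dess–Martin oxidation comes back to the route at methyl ketone 26.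

Step 17. Facial discrimination at the isopropenyl group may be poor, because the intrinsic selectivity of the chiral borane for 1,1-disubstituted alkenes is modest; a mixture of C15 epimers would result. The fallback sets C15 by catalyst-controlled, hydroxyl-directed hydrogenation instead of hydroboration. It sets out from methyl ketone 26: kinetic enolisation of the methyl group with KHMDS and trapping with PhNTf2 at −78 °C should give the isopropenyl triflate F3. Stille coupling with (tributylstannyl)methanol (Pd(PPh3)4, LiCl, dioxane, 90 °C) should give the 2-substituted allylic alcohol F4. Hydrogenation with Ru(OAc)2(BINAP) (whichever enantiomer delivers the 15R configuration), H2, MeOH, which reduces only the allylic-alcohol alkene, comes back to the route at alcohol 29.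

Step 22. Olefination of the hindered α-ketol may be sluggish, or the Lewis-acidic reagent may cause acyloin isomerisation.

Further compounds
F1 | step 15 | tricyclic C10=C11 ethyl enol ether with 14R formyl group trans to C2 (acrolein adduct after equilibration) | O=C[C@@H]1CCC(OCC)=C2[C@H]1[C@@H]3O[C@H]2C/C(C[Si](C)(C)C)=C\CC[C@]3(C)O[Si](CC)(CC)CC
F2 | step 15 | tricyclic enol ether with C14 1-hydroxyethyl group (both carbinol epimers) | CC(O)[C@@H]1CCC(OCC)=C2[C@H]1[C@@H]3O[C@H]2C/C(C[Si](C)(C)C)=C\CC[C@]3(C)O[Si](CC)(CC)CC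
F3 | step 17 | tricyclic enol ether with C14 1-(trifluoromethanesulfonyloxy)vinyl group | C=C(OS(=O)(=O)C(F)(F)F)[C@@H]1CCC(OCC)=C2[C@H]1[C@@H]3O[C@H]2C/C(C[Si](C)(C)C)=C\CC[C@]3(C)O[Si](CC)(CC)CC
F4 | step 17 | tricyclic enol ether with C14 3-hydroxyprop-1-en-2-yl group | C=C(CO)[C@@H]1CCC(OCC)=C2[C@H]1[C@@H]3O[C@H]2C/C(C[Si](C)(C)C)=C\CC[C@]3(C)O[Si](CC)(CC)CC
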